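In the tetrahydrofuran ring (O1; C2 carrying the arylmethyl group; C3 the carbinol; C4 the methylene; C5 carrying the oxoethyl chain) the array O1–C5–C4–C3(OH) is a masked aldol. The key step exploits it: a 4-methylidene-1,3-dioxolane, assembled from a chiral-pool (R)-aryl-lactic acid and an arylpropynal, undergoes an aluminium-triggered Petasis–Ferrier rearrangement in which the acetal ring opens to an enolate/oxocarbenium pair, the C4–C5 bond closes the tetrahydrofuran, and the C3 ketone is reduced in the same flask. One operation thus sets C5 and C3 from the C2 centre. Alkyne hydration and debenzylation complete the synthesis.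

Key step: step 7

Assumption: compounds 1, 5 and 6 are purchased as such, and both phenols are carried as benzyl ethers until the last step.

Step 1
Reactants: 1 4-(benzyloxy)-3-methoxybenzaldehyde
Product: 2 1-(benzyloxy)-4-(2,2-dibromoethenyl)-2-methoxybenzene
Conditions: CBr4, PPh3, Zn dust, CH2Cl2, 0 °C to rt
Reagents that add atoms: carbon tetrabromide, BrC(Br)(Br)Br
Why: Corey–Fuchs dibromo-olefination, in which Ph3P=CBr2 generated in the flask should convert the aryl aldehyde into the 1,1-dibromoalkene by a Wittig reaction that leaves both aryl ethers untouched.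

Step 2
Reactants: 2 1-(benzyloxy)-4-(2,2-dibromoethenyl)-2-methoxybenzene
Product: 4 3-[4-(benzyloxy)-3-methoxyphenyl]prop-2-ynal, via lithium arylacetylide 3 (not isolated)
Conditions: n-BuLi (2.1 equiv), THF, −78 °C; then DMF, −78 to 0 °C; inverse quench into cold aq. KH2PO4
Reagents that add atoms: N,N-dimethylformamide, CN(C)C=O
Why: second half of the Corey–Fuchs sequence, in which bromine–lithium exchange and carbenoid rearrangement should give the lithium acetylide that DMF formylates, the buffered inverse quench releasing the ynal before dimethylamine can add to it.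

Step 3
Reactants: 5 1-(benzyloxy)-4-bromo-2-methoxybenzene; 6 methyl (2R)-oxirane-2-carboxylate (methyl (R)-glycidate)
Product: 8 methyl (2R)-3-[4-(benzyloxy)-3-methoxyphenyl]-2-hydroxypropanoate, via arylmagnesium bromide 7 (not isolated)
Conditions: Mg, THF, reflux; then CuBr·SMe2 (10 mol %), 6, THF, −40 °C; aq. NH4Cl
Reagents that add atoms: none
Why: copper-catalysed SN2 opening of the terminal epoxide carbon by the aryl Grignard reagent should outrun addition to the ester at −40 °C, and since the stereocenter is not a reacting carbon its (R) configuration is taken unchanged from the chiral pool.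

Step 4
Reactants: 8 methyl (2R)-3-[4-(benzyloxy)-3-methoxyphenyl]-2-hydroxypropanoate
Product: 9 (2R)-3-[4-(benzyloxy)-3-methoxyphenyl]-2-hydroxypropanoic acid
Conditions: LiOH·H2O, THF/H2O, 0 °C to rt; then 1 M HCl
Reagents that add atoms: lithium hydroxide, [Li+].[OH-]
Why: ester saponification with LiOH at low temperature should free the acid without epimerising the α-hydroxy stereocenter.

Step 5
Reactants: 9 (2R)-3-[4-(benzyloxy)-3-methoxyphenyl]-2-hydroxypropanoic acid; 4 3-[4-(benzyloxy)-3-methoxyphenyl]prop-2-ynal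
Product: 11 (2R,5R)-5-[4-(benzyloxy)-3-methoxybenzyl]-2-{[4-(benzyloxy)-3-methoxyphenyl]ethynyl}-1,3-dioxolan-4-one, via bis(trimethylsilyl) derivative 10 (not isolated)
Conditions: (Me3Si)2NH, THF, 50 °C, concentrate; then 4, TMSOTf (10 mol %), CH2Cl2, −78 °C; pyridine quench
Reagents that add atoms: none
Why: silyl-triflate-catalysed (Noyori-type) acetalisation of the bis-silylated α-hydroxy acid with the aldehyde should give the dioxolanone with the 2,5-cis isomer favoured under kinetic control, C5 keeping its (R) configuration and the new acetal centre C2 being of no lasting consequence because it is planarised again in step 7.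

Step 6
Reactants: 11 (2R,5R)-5-[4-(benzyloxy)-3-methoxybenzyl]-2-{[4-(benzyloxy)-3-methoxyphenyl]ethynyl}-1,3-dioxolan-4-one
Product: 12 (2R,5R)-5-[4-(benzyloxy)-3-methoxybenzyl]-2-{[4-(benzyloxy)-3-methoxyphenyl]ethynyl}-4-methylidene-1,3-dioxolane
Conditions: Cp2TiMe2 (2 equiv), toluene, 65 °C, dark; filtration through basic alumina
Reagents that add atoms: dimethyltitanocene, C[Ti](C)(C1C=CC=C1)C1C=CC=C1
Why: Petasis methylenation, in which Cp2Ti=CH2 formed by thermolysis of Cp2TiMe2 should olefinate the electrophilic lactone carbonyl through an oxatitanacyclobutane under conditions that are neither acidic nor basic and so preserve the acetal and C5, the carbonyl being expected to capture the carbene faster than the internal alkyne when the reagent is kept near two equivalents.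

Step 7
Reactants: 12 (2R,5R)-5-[4-(benzyloxy)-3-methoxybenzyl]-2-{[4-(benzyloxy)-3-methoxyphenyl]ethynyl}-4-methylidene-1,3-dioxolane
Product: 14 (2R,3R,5R)-2-[4-(benzyloxy)-3-methoxybenzyl]-5-{[4-(benzyloxy)-3-methoxyphenyl]ethynyl}oxolan-3-ol, via oxolan-3-one 13 (not isolated)
Conditions: i-Bu3Al (3 equiv), toluene, −78 to 0 °C; aq. potassium sodium tartrate
Reagents that add atoms: none
Why: i-Bu3Al should bind the enol-ether oxygen and cleave the adjacent acetal C–O bond to an aluminium enolate held next to an alkynyl-stabilised oxocarbenium ion, the enolate methylene carbon (C4) then adding to the oxocarbenium carbon (C5) to give ketone 13, which the same alane reduces by β-hydride transfer from an isobutyl group. The closest known reaction type is the aluminium-mediated Petasis–Ferrier rearrangement of 4-methylidene-1,3-dioxolanes to tetrahydrofuran-3-ols, formally a 1,3 shift of the acetal carbon from oxygen to carbon. The tetrahydrofuran ring closes in a 5-(enolendo)-endo-trig aldol-type mode, which is workable because enolate and oxocarbenium are generated as a tight, aluminium-bridged ion pair. C5 is controlled by C2: the (E)-oxocarbenium should cyclise through the envelope in which the C2 hydrogen, not the arylmethyl group, takes the inside position next to the C5 hydrogen, which places the arylmethyl and alkynyl groups cis whatever the acetal configuration of 12. C3 is controlled by both ring substituents, hydride being delivered to the ketone face opposite to them so that the hydroxyl ends cis to both. The step needs C–C closure to outrun hydride or alkyl transfer to the oxocarbenium ion and needs the alkyne to stay intact, which the intramolecular ion-paired enolate and the low temperature (internal aryl alkynes are hydroaluminated only on warming) should secure.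

Step 8
Reactants: 14 (2R,3R,5R)-2-[4-(benzyloxy)-3-methoxybenzyl]-5-{[4-(benzyloxy)-3-methoxyphenyl]ethynyl}oxolan-3-ol
Product: 15 1-[4-(benzyloxy)-3-methoxyphenyl]-2-{(2R,4R,5R)-5-[4-(benzyloxy)-3-methoxybenzyl]-4-hydroxyoxolan-2-yl}ethan-1-one
Conditions: Ph3PAuNTf2 (5 mol %), H2O (10 equiv), 1,4-dioxane, rt to 40 °C
Reagents that add atoms: water, O
Why: gold-catalysed Markovnikov hydration, in which water should add to the alkyne carbon bearing the electron-rich aryl ring (positive charge stabilised by the para oxygen, and remote from the inductively deactivating ring C–O bond) so that tautomerisation gives the aryl ketone with no stereocenter involved.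

Step 9
Reactants: 15 1-[4-(benzyloxy)-3-methoxyphenyl]-2-{(2R,4R,5R)-5-[4-(benzyloxy)-3-methoxybenzyl]-4-hydroxyoxolan-2-yl}ethan-1-one
Product: 16 renealtin A
Conditions: H2 (1 atm), Pd/C (10 wt %), EtOAc, rt
Reagents that add atoms: none
Why: hydrogenolysis of the two aryl benzyl ethers over Pd/C should be much faster than reduction of the electron-rich aryl ketone, and the neutral conditions should not open the β-alkoxy ketone.

Compound list
1 | 4-(benzyloxy)-3-methoxybenzaldehyde | COc1cc(C=O)ccc1OCc1ccccc1 | starting material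
2 | 1-(benzyloxy)-4-(2,2-dibromoethenyl)-2-methoxybenzene | COc1cc(C=C(Br)Br)ccc1OCc1ccccc1 | intermediate
3 | lithium [4-(benzyloxy)-3-methoxyphenyl]acetylide | [Li]C#Cc1ccc(OCc2ccccc2)c(OC)c1 | intermediate
4 | 3-[4-(benzyloxy)-3-methoxyphenyl]prop-2-ynal | O=CC#Cc1ccc(OCc2ccccc2)c(OC)c1 | intermediate
5 | 1-(benzyloxy)-4-bromo-2-methoxybenzene | COc1cc(Br)ccc1OCc1ccccc1 | starting material
6 | methyl (2R)-oxirane-2-carboxylate | COC(=O)[C@H]1CO1 | starting material
7 | [4-(benzyloxy)-3-methoxyphenyl]magnesium bromide | COc1cc([Mg]Br)ccc1OCc1ccccc1 | intermediate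
8 | methyl (2R)-3-[4-(benzyloxy)-3-methoxyphenyl]-2-hydroxypropanoate | COC(=O)[C@H](O)Cc1ccc(OCc2ccccc2)c(OC)c1 | intermediate
9 | (2R)-3-[4-(benzyloxy)-3-methoxyphenyl]-2-hydroxypropanoic acid | OC(=O)[C@H](O)Cc1ccc(OCc2ccccc2)c(OC)c1 | intermediate
10 | trimethylsilyl (2R)-3-[4-(benzyloxy)-3-methoxyphenyl]-2-[(trimethylsilyl)oxy]propanoate | C[Si](C)(C)OC(=O)[C@H](O[Si](C)(C)C)Cc1ccc(OCc2ccccc2)c(OC)c1 | intermediate
11 | (2R,5R)-5-[4-(benzyloxy)-3-methoxybenzyl]-2-{[4-(benzyloxy)-3-methoxyphenyl]ethynyl}-1,3-dioxolan-4-one (2,5-cis) | O=C1O[C@H](C#Cc2ccc(OCc3ccccc3)c(OC)c2)O[C@@H]1Cc1ccc(OCc2ccccc2)c(OC)c1 | intermediate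
12 | (2R,5R)-5-[4-(benzyloxy)-3-methoxybenzyl]-2-{[4-(benzyloxy)-3-methoxyphenyl]ethynyl}-4-methylidene-1,3-dioxolane | C=C1O[C@H](C#Cc2ccc(OCc3ccccc3)c(OC)c2)O[C@@H]1Cc1ccc(OCc2ccccc2)c(OC)c1 | intermediate
13 | (2R,5R)-2-[4-(benzyloxy)-3-methoxybenzyl]-5-{[4-(benzyloxy)-3-methoxyphenyl]ethynyl}oxolan-3-one (2,5-cis) | COc1cc(C[C@H]2O[C@@H](C#Cc3ccc(OCc4ccccc4)c(OC)c3)CC2=O)ccc1OCc1ccccc1 | intermediate
14 | (2R,3R,5R)-2-[4-(benzyloxy)-3-methoxybenzyl]-5-{[4-(benzyloxy)-3-methoxyphenyl]ethynyl}oxolan-3-ol (all-cis) | COc1cc(C[C@H]2O[C@@H](C#Cc3ccc(OCc4ccccc4)c(OC)c3)C[C@H]2O)ccc1OCc1ccccc1 | intermediate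
15 | 1-[4-(benzyloxy)-3-methoxyphenyl]-2-{(2R,4R,5R)-5-[4-(benzyloxy)-3-methoxybenzyl]-4-hydroxyoxolan-2-yl}ethan-1-one | COc1cc(C[C@H]2O[C@@H](CC(=O)c3ccc(OCc4ccccc4)c(OC)c3)C[C@H]2O)ccc1OCc1ccccc1 | intermediate
16 | renealtin A, 1-(4-hydroxy-3-methoxyphenyl)-2-[(2R,4R,5R)-4-hydroxy-5-(4-hydroxy-3-methoxybenzyl)oxolan-2-yl]ethan-1-one | COc1cc(C[C@H]2O[C@@H](CC(=O)c3ccc(O)c(OC)c3)C[C@H]2O)ccc1O | target

Total step count: 9
Longest linear sequence: 7 steps (steps 3 to 9, from 5 and 6); steps 1 and 2 form the second branch, joined in step 5.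

Steps most likely to fail

Step 6. The titanium methylidene may be captured by the aryl alkyne (titanacyclobutene formation) in competition with the lactone carbonyl, and the enol acetal may hydrolyse on handling. The fallback sets out from 1 and 9 and comes back to the route at 15; it gives up the alkyne as ketone surrogate in favour of a 1,3-dithiane, which offers no π-bond to the carbene. Compound 1 with propane-1,3-dithiol and BF3·OEt2 in CH2Cl2 should give 2-[4-(benzyloxy)-3-methoxyphenyl]-1,3-dithiane F1. Lithiation with n-BuLi in THF and opening of oxirane should give the dithianyl ethanol F2. Parikh–Doering oxidation (SO3·pyridine, DMSO, i-Pr2NEt) should give the dithianyl acetaldehyde F3. Condensation of F3 with 9 under the conditions of step 5 (through 10) should give the dioxolanone F4. Cp2TiMe2 should then give the methylidene dioxolane F5, and i-Bu3Al under the conditions of step 7 the all-cis tetrahydrofuranol F6. Hydrolysis of the dithiane with MeI and CaCO3 in aqueous MeCN should deliver 15.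

Step 7. Hydride or isobutyl transfer from the alane to the oxocarbenium ion may occur before C–C closure (reductive acetal opening). The slim alkynyl group may erode 2,5-cis control, the alkyne may be hydroaluminated, or facial selectivity in the ketone reduction may be poor. The fallback sets out from 12 and comes back at 14; it separates the two events and changes both reagents. Me2AlCl, which carries no β-hydrogen, in CH2Cl2 at −78 °C should stop at the isolated ketone 13 and allow equilibration toward the cis ring through reversible ring opening. LiB(s-Bu)3H in THF at −78 °C should then deliver hydride from the face opposite to the two ring substituents to give 14. No compound outside the list is made (F0).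

Step 8. Intramolecular hydroalkoxylation of the gold-activated alkyne by the cis C3 hydroxyl may compete with attack of water and erode the regiocontrol of oxygen delivery. The fallback sets out from 14 and comes back at 15; it removes the competing nucleophile before the hydration. TESCl and imidazole in CH2Cl2 should give the C3 triethylsilyl ether of 14 F7. Hydration with Ph3PAuNTf2 in wet 1,4-dioxane should give the silyl-protected aryl ketone F8. AcOH/THF/H2O at rt should remove the silyl group and give 15.

Further compounds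
F1 | step 6 | 2-[4-(benzyloxy)-3-methoxyphenyl]-1,3-dithiane | COc1cc(C2SCCCS2)ccc1OCc1ccccc1
F2 | step 6 | 2-{2-[4-(benzyloxy)-3-methoxyphenyl]-1,3-dithian-2-yl}ethan-1-ol | COc1cc(C2(CCO)SCCCS2)ccc1OCc1ccccc1
F3 | step 6 | {2-[4-(benzyloxy)-3-methoxyphenyl]-1,3-dithian-2-yl}acetaldehyde | COc1cc(C2(CC=O)SCCCS2)ccc1OCc1ccccc1
F4 | step 6 | (2R,5R)-5-[4-(benzyloxy)-3-methoxybenzyl]-2-({2-[4-(benzyloxy)-3-methoxyphenyl]-1,3-dithian-2-yl}methyl)-1,3-dioxolan-4-one | O=C1O[C@H](CC2(c3ccc(OCc4ccccc4)c(OC)c3)SCCCS2)O[C@@H]1Cc1ccc(OCc2ccccc2)c(OC)c1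
F5 | step 6 | (2R,5R)-5-[4-(benzyloxy)-3-methoxybenzyl]-2-({2-[4-(benzyloxy)-3-methoxyphenyl]-1,3-dithian-2-yl}methyl)-4-methylidene-1,3-dioxolane | C=C1O[C@H](CC2(c3ccc(OCc4ccccc4)c(OC)c3)SCCCS2)O[C@@H]1Cc1ccc(OCc2ccccc2)c(OC)c1
F6 | step 6 | (2R,3R,5R)-2-[4-(benzyloxy)-3-methoxybenzyl]-5-({2-[4-(benzyloxy)-3-methoxyphenyl]-1,3-dithian-2-yl}methyl)oxolan-3-ol | COc1cc(C[C@H]2O[C@@H](CC3(c4ccc(OCc5ccccc5)c(OC)c4)SCCCS3)C[C@H]2O)ccc1OCc1ccccc1
F0 | step 7 | none | none
F7 | step 8 | C3 triethylsilyl ether of 14, all-cis 2-[4-(benzyloxy)-3-methoxybenzyl]-5-{[4-(benzyloxy)-3-methoxyphenyl]ethynyl}-3-[(triethylsilyl)oxy]oxolane | COc1cc(C[C@H]2O[C@@H](C#Cc3ccc(OCc4ccccc4)c(OC)c3)C[C@H]2O[Si](CC)(CC)CC)ccc1OCc1ccccc1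
F8 | step 8 | C4 triethylsilyl ether of 15, all-cis 1-[4-(benzyloxy)-3-methoxyphenyl]-2-{5-[4-(benzyloxy)-3-methoxybenzyl]-4-[(triethylsilyl)oxy]oxolan-2-yl}ethan-1-one | COc1cc(C[C@H]2O[C@@H](CC(=O)c3ccc(OCc4ccccc4)c(OC)c3)C[C@H]2O[Si](CC)(CC)CC)ccc1OCc1ccccc1
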